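The synthesis rests on the C6–C7 bond, which links the quaternary peroxy carbon C6 of the 1,2-dioxane ring to the first CH2 of the side chain (chain numbering: lactone carbonyl C1, peroxy carbons C3 and C6, lactone carbinol carbon C4). The key step exploits that the C6 methyl group and the C6–O bond can both arrive later by Markovnikov H/O–O addition to a C6=CH2 unit, so the bond is made as an sp3–sp2 bond: Negishi coupling of the complete (S)-configured dienyl alkylzinc iodide with the enol triflate of an (R)-butenolide from citramalic acid. This one operation assembles the whole carbon skeleton; peroxidation and oxa-Michael closure onto C3 then build the bicycle.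

Key step: step 13

Remark: C7 is the first side-chain CH2 and C8 the methyl-bearing side-chain stereocentre; oxygen capture by the C6 radical in step 14 has no facial control, so both C6 epimers are carried into step 15 and separated there.

Step 1
Reactants: 1 (R)-citramalic acid
Product: 2 2-[(4R)-2,2,4-trimethyl-5-oxo-1,3-dioxolan-4-yl]acetic acid
Conditions: Me2C(OMe)2, TsOH·H2O (cat.), CH2Cl2, rt
Reagents that add atoms: 2,2-dimethoxypropane, COC(C)(C)OC
Why: Acid-catalysed transketalisation (acetonide formation) should tie the tertiary hydroxyl and its neighbouring carboxyl into the five-membered dioxolanone and leave the CH2CO2H arm free, so the future C4 centre comes unchanged from the chiral pool.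

Step 2
Reactants: 2 2-[(4R)-2,2,4-trimethyl-5-oxo-1,3-dioxolan-4-yl]acetic acid
Product: 4 (5R)-2,2,5-trimethyl-5-(2-oxopropyl)-1,3-dioxolan-4-one, via acid chloride 3 (not isolated)
Conditions: (COCl)2, DMF (cat.), CH2Cl2, 0 °C to rt; then Me2CuLi, Et2O, −78 °C
Reagents that add atoms: lithium dimethylcuprate, [Li+].C[Cu-]C
Why: Acylation of a Gilman cuprate by the acid chloride (ketone synthesis) should stop at the methyl ketone, because the cuprate adds neither to ketones nor to the dioxolanone at −78 °C.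

Step 3
Reactants: 4 (5R)-2,2,5-trimethyl-5-(2-oxopropyl)-1,3-dioxolan-4-one
Product: 6 3-[(4R)-2,2,4-trimethyl-5-oxo-1,3-dioxolan-4-yl]prop-1-en-2-yl trifluoromethanesulfonate, via lithium enolate 5 (not isolated)
Conditions: LiN(i-Pr)2, THF, −78 °C; then N-(5-chloro-2-pyridyl)bis(trifluoromethanesulfonimide), −78 °C
Reagents that add atoms: N-(5-chloro-2-pyridyl)bis(trifluoromethanesulfonimide), FC(F)(F)S(=O)(=O)N(c1ccc(Cl)cn1)S(=O)(=O)C(F)(F)F
Why: Kinetic deprotonation at the methyl group (the methylene is neopentylic) and immediate O-sulfonylation at −78 °C (kinetic enol triflate formation) should give the terminal enol triflate before the enolate can attack the dioxolanone carbonyl.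

Step 4
Reactants: 6 3-[(4R)-2,2,4-trimethyl-5-oxo-1,3-dioxolan-4-yl]prop-1-en-2-yl trifluoromethanesulfonate
Product: 7 3-[(4R)-5-hydroxy-2,2,4-trimethyl-1,3-dioxolan-4-yl]prop-1-en-2-yl trifluoromethanesulfonate (lactol)
Conditions: i-Bu2AlH (1.1 equiv), CH2Cl2, −78 °C; aq. potassium sodium tartrate work-up
Reagents that add atoms: none
Why: Partial reduction of the activated dioxolanone carbonyl by i-Bu2AlH at low temperature should stop at the aluminium hemiacetal (ester-to-lactol reduction), and the enol triflate is inert to the hydride.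

Step 5
Reactants: 7 3-[(4R)-5-hydroxy-2,2,4-trimethyl-1,3-dioxolan-4-yl]prop-1-en-2-yl trifluoromethanesulfonate; 8 methyl (triphenylphosphoranylidene)acetate
Product: 11 3-[(2R)-2-methyl-5-oxo-2,5-dihydrofuran-2-yl]prop-1-en-2-yl trifluoromethanesulfonate, via hydroxy aldehyde 9 (not isolated), via (Z)-hydroxy enoate 10 (not isolated)
Conditions: MeOH, 0 °C to rt; then TsOH (cat.), CH2Cl2, rt
Reagents that add atoms: none
Why: In methanol the lactol opens to the α-hydroxy aldehyde, whose Wittig reaction with the stabilised ylide is (Z)-selective for α-oxygenated aldehydes in protic solvent, and the (Z)-γ-hydroxy ester lactonises to the butenolide without touching the quaternary centre.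

Step 6
Reactants: 12 phenylacetaldehyde; 13 2-(triphenylphosphoranylidene)propanal
Product: 14 (2E)-2-methyl-4-phenylbut-2-enal
Conditions: toluene, 80 °C
Reagents that add atoms: none
Why: Wittig olefination with the formyl-stabilised ylide should give the (E)-trisubstituted enal, as stabilised ylides react under thermodynamic control.

Step 7
Reactants: 14 (2E)-2-methyl-4-phenylbut-2-enal; 15 ethyl 2-(triphenylphosphoranylidene)propanoate
Product: 16 ethyl (2E,4E)-2,4-dimethyl-6-phenylhexa-2,4-dienoate
Conditions: toluene, 90 °C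
Reagents that add atoms: none
Why: A second (E)-selective Wittig reaction with the ester-stabilised ylide should extend the enal to the (2E,4E)-dienoate.

Step 8
Reactants: 16 ethyl (2E,4E)-2,4-dimethyl-6-phenylhexa-2,4-dienoate
Product: 17 (2E,4E)-2,4-dimethyl-6-phenylhexa-2,4-dien-1-ol
Conditions: i-Bu2AlH (2.2 equiv), CH2Cl2, −78 °C
Reagents that add atoms: none
Why: 1,2-Reduction of the conjugated ester by i-Bu2AlH should give the allylic alcohol and leave the diene geometry intact.

Step 9
Reactants: 17 (2E,4E)-2,4-dimethyl-6-phenylhexa-2,4-dien-1-ol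
Product: 18 [(2E,4E)-6-bromo-3,5-dimethylhexa-2,4-dien-1-yl]benzene
Conditions: CBr4, PPh3, CH2Cl2, 0 °C
Reagents that add atoms: carbon tetrabromide, BrC(Br)(Br)Br
Why: The Appel reaction converts the primary allylic alcohol into the bromide under neutral conditions by SN2 displacement on the alkoxyphosphonium ion, which avoids allylic transposition.

Step 10
Reactants: 18 [(2E,4E)-6-bromo-3,5-dimethylhexa-2,4-dien-1-yl]benzene; 19 (4R)-4-benzyl-3-propanoyl-1,3-oxazolidin-2-one
Product: 21 (4R)-4-benzyl-3-[(2S,4E,6E)-2,4,6-trimethyl-8-phenylocta-4,6-dienoyl]-1,3-oxazolidin-2-one, via sodium (Z)-enolate 20 (not isolated)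
Conditions: NaN(SiMe3)2, THF, −78 °C; then 18, −78 to −20 °C
Reagents that add atoms: none
Why: Evans asymmetric alkylation: the chelated (Z)-enolate is attacked by the allylic bromide on the face opposite the benzyl group of the (R)-auxiliary, which sets the (S) configuration of the methyl-bearing carbon (C8 of the target).

Step 11
Reactants: 21 (4R)-4-benzyl-3-[(2S,4E,6E)-2,4,6-trimethyl-8-phenylocta-4,6-dienoyl]-1,3-oxazolidin-2-one
Product: 22 (2S,4E,6E)-2,4,6-trimethyl-8-phenylocta-4,6-dien-1-ol
Conditions: LiBH4, MeOH (1 equiv), THF, 0 °C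
Reagents that add atoms: none
Why: Reductive cleavage of the N-acyloxazolidinone with LiBH4 should release the primary alcohol and the auxiliary without epimerising the α-centre.

Step 12
Reactants: 22 (2S,4E,6E)-2,4,6-trimethyl-8-phenylocta-4,6-dien-1-ol
Product: 23 [(2E,4E,7S)-8-iodo-3,5,7-trimethylocta-2,4-dien-1-yl]benzene
Conditions: I2, PPh3, imidazole, CH2Cl2, 0 °C
Reagents that add atoms: iodine, II
Why: Appel-type iodination replaces the primary hydroxyl by iodide through SN2 at CH2, so the adjacent stereocentre is not touched.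

Step 13
Reactants: 23 [(2E,4E,7S)-8-iodo-3,5,7-trimethylocta-2,4-dien-1-yl]benzene; 11 3-[(2R)-2-methyl-5-oxo-2,5-dihydrofuran-2-yl]prop-1-en-2-yl trifluoromethanesulfonate
Product: 25 (5R)-5-methyl-5-[(4R,6E,8E)-4,6,8-trimethyl-2-methylidene-10-phenyldeca-6,8-dien-1-yl]furan-2(5H)-one, via alkylzinc iodide 24 (not isolated)
Conditions: Zn dust (activated with BrCH2CH2Br and Me3SiCl), LiCl, THF, 40 °C; then 11, PdCl2(dppf) (5 mol%), THF–NMP, 25 to 50 °C
Reagents that add atoms: none
Why: Negishi sp3–sp2 cross-coupling: LiCl-assisted insertion of zinc into the primary C–I bond gives the alkylzinc iodide, zerovalent palladium adds oxidatively to the C–O bond of the enol triflate, and transmetalation followed by reductive elimination forges the C6–C7 bond. The closest known reaction type is the palladium-catalysed coupling of functionalised primary alkylzinc halides with alkenyl triflates. No ring is closed and no stereocentre is formed; the (S) centre next to the zinc-bearing CH2 and the quaternary (R) centre of the butenolide take no part and should survive (the side-chain centre is labelled 4R in 25 only because the CIP priorities change). The step needs chemoselectivity for the enol triflate over the butenolide (no 1,4-addition, no ring opening) and reductive elimination faster than β-hydride elimination; the low nucleophilicity of the alkylzinc iodide and the wide bite angle of dppf should secure both. The product holds the complete carbon skeleton with C6 as the internal carbon of a 1,1-disubstituted alkene, ready for Markovnikov H/O–O addition.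

Step 14
Reactants: 25 (5R)-5-methyl-5-[(4R,6E,8E)-4,6,8-trimethyl-2-methylidene-10-phenyldeca-6,8-dien-1-yl]furan-2(5H)-one
Product: 26 (5R)-5-methyl-5-[(4S,6E,8E)-2,4,6,8-tetramethyl-10-phenyl-2-(triethylsilylperoxy)deca-6,8-dien-1-yl]furan-2(5H)-one (C6 epimer mixture)
Conditions: Co(thd)2 (10 mol%; thd = 2,2,6,6-tetramethylheptane-3,5-dionate), O2 (1 atm), Et3SiH, ClCH2CH2Cl, rt
Reagents that add atoms: dioxygen, O=O; triethylsilane, CC[SiH](CC)CC
Why: Mukaiyama–Isayama hydroperoxysilylation: hydrogen-atom transfer from a cobalt hydride to the unhindered =CH2 terminus (which becomes the C6 methyl) gives the tertiary C6 radical, which is captured by O2 and silylated with Markovnikov regiochemistry; the diene offers only substituted termini and should react more slowly, and the planar radical has no facial bias, so both C6 epimers are expected.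

Step 15
Reactants: 26 (5R)-5-methyl-5-[(4S,6E,8E)-2,4,6,8-tetramethyl-10-phenyl-2-(triethylsilylperoxy)deca-6,8-dien-1-yl]furan-2(5H)-one (C6 epimer mixture)
Product: 28 (3R,4R,6R,8S,10E,12E)-3,6-epidioxy-4,6,8,10,12-pentamethyl-14-phenyltetradeca-10,12-dien-4-olide, via hydroperoxide 27 (not isolated)
Conditions: HCl (cat.), MeOH, 0 °C; then Et2NH, CF3CH2OH, rt; chromatographic separation of the C6 epimers
Reagents that add atoms: none
Why: Acidic methanolysis cleaves the O–Si bond, and the amine-mediated 6-exo-trig oxa-Michael addition of the hydroperoxide to C3 of the butenolide can only occur on the face that carries C5, so C4 dictates the cis ring fusion and the (3R) centre, while the (6R) epimer is isolated by chromatography from its (6S) companion.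

Compound list
1 | (R)-citramalic acid, (2R)-2-hydroxy-2-methylbutanedioic acid | OC(=O)C[C@@](C(=O)O)(C)O | starting material
2 | 2-[(4R)-2,2,4-trimethyl-5-oxo-1,3-dioxolan-4-yl]acetic acid | OC(=O)C[C@@]1(C)OC(C)(C)OC1=O | intermediate
3 | 2-[(4R)-2,2,4-trimethyl-5-oxo-1,3-dioxolan-4-yl]acetyl chloride | ClC(=O)C[C@@]1(C)OC(C)(C)OC1=O | intermediate (not isolated)
4 | (5R)-2,2,5-trimethyl-5-(2-oxopropyl)-1,3-dioxolan-4-one | CC(=O)C[C@@]1(C)OC(C)(C)OC1=O | intermediate
5 | lithium 3-[(4R)-2,2,4-trimethyl-5-oxo-1,3-dioxolan-4-yl]prop-1-en-2-olate | [Li]OC(=C)C[C@@]1(C)OC(C)(C)OC1=O | intermediate (not isolated)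
6 | 3-[(4R)-2,2,4-trimethyl-5-oxo-1,3-dioxolan-4-yl]prop-1-en-2-yl trifluoromethanesulfonate | C=C(OS(=O)(=O)C(F)(F)F)C[C@@]1(C)OC(C)(C)OC1=O | intermediate
7 | 3-[(4R)-5-hydroxy-2,2,4-trimethyl-1,3-dioxolan-4-yl]prop-1-en-2-yl trifluoromethanesulfonate (lactol, both epimers at the hemiacetal carbon) | C=C(OS(=O)(=O)C(F)(F)F)C[C@@]1(C)OC(C)(C)OC1O | intermediate
8 | methyl (triphenylphosphoranylidene)acetate | COC(=O)C=P(c1ccccc1)(c1ccccc1)c1ccccc1 | starting material
9 | (4R)-4-hydroxy-4-methyl-5-oxopent-1-en-2-yl trifluoromethanesulfonate | C=C(OS(=O)(=O)C(F)(F)F)C[C@@](C)(O)C=O | intermediate (not isolated)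
10 | methyl (2Z,4R)-4-hydroxy-4-methyl-6-[(trifluoromethanesulfonyl)oxy]hepta-2,6-dienoate | C=C(OS(=O)(=O)C(F)(F)F)C[C@@](C)(O)/C=C\C(=O)OC | intermediate (not isolated)
11 | 3-[(2R)-2-methyl-5-oxo-2,5-dihydrofuran-2-yl]prop-1-en-2-yl trifluoromethanesulfonate | C=C(OS(=O)(=O)C(F)(F)F)C[C@@]1(C)OC(=O)C=C1 | intermediate
12 | phenylacetaldehyde | O=CCc1ccccc1 | starting material
13 | 2-(triphenylphosphoranylidene)propanal | CC(C=O)=P(c1ccccc1)(c1ccccc1)c1ccccc1 | starting material
14 | (2E)-2-methyl-4-phenylbut-2-enal | CC(=C\Cc1ccccc1)/C=O | intermediate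
15 | ethyl 2-(triphenylphosphoranylidene)propanoate | CCOC(=O)C(C)=P(c1ccccc1)(c1ccccc1)c1ccccc1 | starting material
16 | ethyl (2E,4E)-2,4-dimethyl-6-phenylhexa-2,4-dienoate | CC(=C\Cc1ccccc1)/C=C(\C)C(=O)OCC | intermediate
17 | (2E,4E)-2,4-dimethyl-6-phenylhexa-2,4-dien-1-ol | CC(=C\Cc1ccccc1)/C=C(\C)CO | intermediate
18 | [(2E,4E)-6-bromo-3,5-dimethylhexa-2,4-dien-1-yl]benzene | CC(=C\Cc1ccccc1)/C=C(\C)CBr | intermediate
19 | (4R)-4-benzyl-3-propanoyl-1,3-oxazolidin-2-one | CCC(=O)N1[C@H](Cc2ccccc2)COC1=O | starting material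
20 | sodium (Z)-enolate of 19 | C/C=C(\O[Na])N1[C@H](Cc2ccccc2)COC1=O | intermediate (not isolated)
21 | (4R)-4-benzyl-3-[(2S,4E,6E)-2,4,6-trimethyl-8-phenylocta-4,6-dienoyl]-1,3-oxazolidin-2-one | CC(=C\Cc1ccccc1)/C=C(\C)C[C@H](C)C(=O)N1[C@H](Cc2ccccc2)COC1=O | intermediate
22 | (2S,4E,6E)-2,4,6-trimethyl-8-phenylocta-4,6-dien-1-ol | CC(=C\Cc1ccccc1)/C=C(\C)C[C@H](C)CO | intermediate
23 | [(2E,4E,7S)-8-iodo-3,5,7-trimethylocta-2,4-dien-1-yl]benzene | CC(=C\Cc1ccccc1)/C=C(\C)C[C@H](C)CI | intermediate
24 | [(2S,4E,6E)-2,4,6-trimethyl-8-phenylocta-4,6-dien-1-yl]zinc iodide | CC(=C\Cc1ccccc1)/C=C(\C)C[C@H](C)C[Zn]I | intermediate (not isolated)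
25 | (5R)-5-methyl-5-[(4R,6E,8E)-4,6,8-trimethyl-2-methylidene-10-phenyldeca-6,8-dien-1-yl]furan-2(5H)-one | CC(=C\Cc1ccccc1)/C=C(\C)C[C@H](C)CC(=C)C[C@@]1(C)OC(=O)C=C1 | intermediate
26 | (5R)-5-methyl-5-[(4S,6E,8E)-2,4,6,8-tetramethyl-10-phenyl-2-(triethylsilylperoxy)deca-6,8-dien-1-yl]furan-2(5H)-one (both epimers at the peroxy carbon) | CC(=C\Cc1ccccc1)/C=C(\C)C[C@H](C)CC(C)(OO[Si](CC)(CC)CC)C[C@@]1(C)OC(=O)C=C1 | intermediate
27 | (5R)-5-[(4S,6E,8E)-2-hydroperoxy-2,4,6,8-tetramethyl-10-phenyldeca-6,8-dien-1-yl]-5-methylfuran-2(5H)-one (both epimers at the peroxy carbon) | CC(=C\Cc1ccccc1)/C=C(\C)C[C@H](C)CC(C)(OO)C[C@@]1(C)OC(=O)C=C1 | intermediate (not isolated)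
28 | (3R,4R,6R,8S,10E,12E)-3,6-epidioxy-4,6,8,10,12-pentamethyl-14-phenyltetradeca-10,12-dien-4-olide | CC(=C\Cc1ccccc1)/C=C(\C)C[C@H](C)C[C@]1(C)C[C@@]2(C)OC(=O)C[C@H]2OO1 | target

Total step count: 15.
Longest linear sequence: 10 steps (steps 6 to 12, then 13 to 15).

Steps most likely to fail

Step 14. Hydrogen-atom transfer may also reach the conjugated diene or the butenolide, and oxygen capture at C6 has no facial preference, so material is lost both to over-reaction and to the C6 epimer. The fallback replaces the radical addition by an ionic Markovnikov addition, which is fastest at an unhindered 1,1-disubstituted alkene. It sets out from 25: Hg(OAc)2 and ethereal H2O2 in CH2Cl2 at 0 °C (peroxymercuration) should give the β-mercurio hydroperoxide F1; Et2NH in CF3CH2OH closes the dioxane ring to the mercurated bicyclic peroxide F2; alkaline NaBH4 at 0 °C then removes mercury, turns the CH2HgOAc group into the C6 methyl and comes back to the route at 28, again after separation of the C6 epimer.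

Step 13. Zinc insertion or transmetalation may be slow, and β-hydride elimination from the alkylpalladium intermediate or hydrolysis of the enol triflate may then take over. The fallback makes the same bond as a ketone C–C bond before the butenolide exists. It sets out from 2 and from zinc reagent 24: EtSH, DCC and DMAP convert 2 into the S-ethyl thioester F3; Fukuyama coupling of F3 with 24 (PdCl2(PPh3)2, toluene) gives the ketone F4; Wittig methylenation (Ph3P=CH2, THF, 0 °C) gives the 1,1-disubstituted alkene F5; i-Bu2AlH at −78 °C gives the lactol F6, and the Wittig–lactonisation of step 5 with 8 comes back to the route at 25.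

Step 15. The hindered tertiary hydroperoxide may add slowly, and under base the peroxide may fragment instead (retro-addition, Kornblum–DeLaMare-type cleavage at C3); the C6 epimers may also co-elute. The fallback closes the peroxide ring on an open-chain enoate and forms the lactone last. It sets out from lactol 7: Wittig reaction with 8 in CH2Cl2 gives the (E)-hydroxy ester F7, which cannot lactonise; Negishi coupling with 24 as in step 13 gives the triene ester F8; cobalt-mediated peroxidation as in step 14 gives the silyl peroxide F9; desilylation and Et2NH in CF3CH2OH give the monocyclic dioxane ester F10 by reversible conjugate addition, so its C3 epimers can equilibrate; TsOH in CH2Cl2 then lactonises the isomer whose C4 hydroxyl is cis to the acetate arm and comes back to the route at 28.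

Further compounds
F1 | step 14 | (5R)-5-[(4S,6E,8E)-2-[(acetoxymercurio)methyl]-2-hydroperoxy-4,6,8-trimethyl-10-phenyldeca-6,8-dien-1-yl]-5-methylfuran-2(5H)-one (both epimers at the peroxy carbon) | CC(=C\Cc1ccccc1)/C=C(\C)C[C@H](C)CC(C[Hg]OC(C)=O)(OO)C[C@@]1(C)OC(=O)C=C1
F2 | step 14 | (3R,4R,8S,10E,12E)-6-[(acetoxymercurio)methyl]-3,6-epidioxy-4,8,10,12-tetramethyl-14-phenyltetradeca-10,12-dien-4-olide (both C6 epimers) | CC(=C\Cc1ccccc1)/C=C(\C)C[C@H](C)CC1(C[Hg]OC(C)=O)C[C@@]2(C)OC(=O)C[C@H]2OO1
F3 | step 13 | S-ethyl 2-[(4R)-2,2,4-trimethyl-5-oxo-1,3-dioxolan-4-yl]ethanethioate | CCSC(=O)C[C@@]1(C)OC(C)(C)OC1=O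
F4 | step 13 | (5R)-2,2,5-trimethyl-5-[(4S,6E,8E)-4,6,8-trimethyl-2-oxo-10-phenyldeca-6,8-dien-1-yl]-1,3-dioxolan-4-one | CC(=C\Cc1ccccc1)/C=C(\C)C[C@H](C)CC(=O)C[C@@]1(C)OC(C)(C)OC1=O
F5 | step 13 | (5R)-2,2,5-trimethyl-5-[(4R,6E,8E)-4,6,8-trimethyl-2-methylidene-10-phenyldeca-6,8-dien-1-yl]-1,3-dioxolan-4-one | CC(=C\Cc1ccccc1)/C=C(\C)C[C@H](C)CC(=C)C[C@@]1(C)OC(C)(C)OC1=O
F6 | step 13 | (5R)-2,2,5-trimethyl-5-[(4R,6E,8E)-4,6,8-trimethyl-2-methylidene-10-phenyldeca-6,8-dien-1-yl]-1,3-dioxolan-4-ol (both epimers at the hemiacetal carbon) | CC(=C\Cc1ccccc1)/C=C(\C)C[C@H](C)CC(=C)C[C@@]1(C)OC(C)(C)OC1O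
F7 | step 15 | methyl (2E,4R)-4-hydroxy-4-methyl-6-[(trifluoromethanesulfonyl)oxy]hepta-2,6-dienoate | C=C(OS(=O)(=O)C(F)(F)F)C[C@@](C)(O)/C=C/C(=O)OC
F8 | step 15 | methyl (2E,4R,8R,10E,12E)-4-hydroxy-4,8,10,12-tetramethyl-6-methylidene-14-phenyltetradeca-2,10,12-trienoate | CC(=C\Cc1ccccc1)/C=C(\C)C[C@H](C)CC(=C)C[C@@](C)(O)/C=C/C(=O)OC
F9 | step 15 | methyl (2E,4R,8S,10E,12E)-4-hydroxy-4,6,8,10,12-pentamethyl-14-phenyl-6-(triethylsilylperoxy)tetradeca-2,10,12-trienoate (both C6 epimers) | CC(=C\Cc1ccccc1)/C=C(\C)C[C@H](C)CC(C)(OO[Si](CC)(CC)CC)C[C@@](C)(O)/C=C/C(=O)OC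
F10 | step 15 | methyl 2-{(4R)-4-hydroxy-4,6-dimethyl-6-[(2S,4E,6E)-2,4,6-trimethyl-8-phenylocta-4,6-dien-1-yl]-1,2-dioxan-3-yl}acetate (epimers at C3 and C6) | CC(=C\Cc1ccccc1)/C=C(\C)C[C@H](C)CC1(C)C[C@@](C)(O)C(CC(=O)OC)OO1
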